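## Analysis of the target

The core is numbered as follows: C1 is the geranyl bridgehead next to the gem-dimethyl carbon C8; C2, C3 and C4 are the triketone arc with the aroyl group on C3; C5 is the other geranyl bridgehead; C6 is CH2; C7 is the prenyl methine; C9 is the bridging ketone. The target 28 is a type B polyprenylated acylphloroglucinol built on a bicyclo[3.3.1]nonane-2,4,9-trione. Ring A (C1, C2, C3, C4, C5, C9) is an enolised β-triketone carrying the 3,4-dihydroxybenzoyl group on C3, and ring B (C5, C6, C7, C8, C1, C9) is a cyclohexanone holding C7 and C8. There are three stereocentres, the quaternary bridgeheads C1 and C5 (each with an (E)-geranyl group) and C7; because the one-carbon bridge ties C1 to C5, only the absolute configuration of C7 and its relation to C5 need control. In 28 the C7 prenyl group is equatorial on ring B, cis to the C5 geranyl group and turned away from ring A (1S,5S,7R in this numbering). Sensitive groups are five trisubstituted side-chain alkenes (two of fixed E geometry), an oxidation-prone catechol, and an acidic, chelating triketone enol that cyclises onto prenyl-type alkenes under acid. The difficulty lies in the contiguous congested carbons C5, C9, C1 and C8, and in bridgeheads that cannot form planar enolates once the bicycle is closed. The strategy rests on one observation: C9, C5, C6, C7 and C8 form a cyclopentanone that can enolise only at C5 (C8 is quaternary), and C4–C3–C2–C1 are the four carbons of diketene 13 at the correct oxidation level.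

## Retrosynthetic reasoning

**28 ⇐ 27 ⇐ 26.** The last two operations only uncover functionality: the two aryl O–Si bonds and the enol O–CH3 bond. The catechol is freed last because it would not survive the oxidant and the carbanion steps. The methyl enol ether is kept until then because it turns the acidic triketone into a neutral vinylogous ester that tolerates strong base.

**26 ⇐ 21 + 24.** The C3–aroyl bond is cut. In 21 both bridgeheads are quaternary, so the vinylic C3–H is the only removable proton and the acylation site is unambiguous. The acid chloride 24 comes from acid 22 through the persilylated ester 23.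

**21 ⇐ 19 + 9.** The C1–CH2 bond of the second geranyl group is cut. C1 becomes a bridgehead methine between two carbonyls only after the bicycle exists, so this bond has to be made late; the forward step is alkylation of a pyramidal bridgehead enolate with the allylic bromide 9.

**19 ⇐ 18 ⇐ 16.** After removing the enol methyl group, the C8–C1 bond of 18 is cut and C8 is reconnected to C9. This converts the bridged trione into the cis-fused hydroxy dione 16, replacing the construction of a bicyclo[3.3.1]nonane by that of a hydrindane. The forward reaction must oxidise C1 and move C8 from C9 to C1 in one 1,2-shift.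

**16 ⇐ 12 + 13.** Two bonds are cut, C5–C4 and C1–C9. This removes ring A, the C5 quaternary centre and the angular carbinol at once and leaves the monocyclic silyl enol ether 12 and the four-carbon lactone 13. The forward step must acylate C5 on the face opposite the C7 prenyl group and close the ring by aldol addition to C9.

**12 ⇐ 11 ⇐ 8 + 9.** The O–Si bond and then the C5–CH2 bond of the first geranyl group are cut. C5 is the only enolisable position of ketone 8, so alkylation and later enolisation need no regiocontrol.

**8 ⇐ 6 + 7; 6 ⇐ 5 ⇐ 4.** The prenyl C=C bond is cut to aldehyde 6 and the isopropyl phosphonium salt 7. The aldehyde is reached from keto ester 4 by a reduction–oxidation pair through diol 5, which also corrects any over-reduction of the ketone in the preceding step.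

**4 ⇐ 3 ⇐ 1 + 2.** The C7–H bond is cut: the only independent stereocentre is set by asymmetric conjugate reduction of enoate 3. Enoate 3 comes from one olefination of the symmetric dione 1 with phosphonate 2.

## Alternatives that were turned down

**Alternative 1:** Ring B is cut at C5–C6 and C7–C8 into a four-carbon silyloxy diene A2 (from mesityl oxide A1) and the acrylimide A3. A chiral bis(oxazoline)–Cu(OTf)2 catalyst (divalent copper) would promote the Diels–Alder reaction to cyclohexene A4.
- For: C7 is set by a thoroughly studied catalytic cycloaddition from cheap achiral materials, and ring B arrives six-membered with a regiodefined enol ether at C9.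
- Against: the reacting diene terminus is the fully substituted gem-dimethyl carbon, whose cis methyl disfavours the s-cis conformer. With a strong Lewis acid such dienes tend to react stepwise at the unsubstituted terminus and stop at the open conjugate adduct.
- Against: A4 contains neither ring A nor a quaternary bridgehead nor a geranyl group. The imide must still become a prenyl group, C5 must be alkylated, a three-carbon malonyl-type unit bridged across C1 and C5 (typically a low-yielding operation), and C1 alkylated.
- Comparison: Alternative 1 is stronger on enantiocontrol at C7 and needs no ring expansion. The chosen route offers a key step that delivers ring A, the C5 quaternary centre and C1 in one operation, and a shorter path from the stereocentre to the complete trione.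

**Alternative 2:** Both bridgehead–geranyl bonds are cut together. The bis(N-hydroxyphthalimide) ester A5 would couple twice with geranyl methyl carbonate A6 under NiBr2(dme) (divalent nickel precatalyst), a bipyridine ligand and zinc or a cathode, to give A7, which has the structure of compound 21.
- For: both geranyl groups enter in one late step, no strong base is needed, bridgehead radicals tolerate pyramidal geometry, and analogues are easy to vary.
- Against: A5 is a trione enol ether with two bridgehead carboxyl groups and the C7 stereocentre, and is no easier to make than 19.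
- Against: the radicals are flanked by two carbonyls and must form quaternary centres (at C1 next to C8), so reduction to C–H competes.
- Against: a nickel allyl from A6 can couple at either terminus and scramble the E geometry; two such events on one molecule multiply the loss.
- Comparison: Alternative 2 is stronger on convergence and avoids bridgehead deprotonation, a real risk of step 11. The chosen route offers two SN2 alkylations with bromide 9 that preserve linear connectivity and E geometry, the first on a simple monocyclic ketone.

**Alternative 3:** The C8–C1 bond is cut. The symmetric dimethoxycyclohexadiene A8 carries on its quaternary carbon a geranyl group and a lavandulyl-type chain. A cobalt hydride from Co(salen) (divalent cobalt) and a silane, with an N-fluoropyridinium oxidant or an anode, would add H to the isopropenyl CH2. The resulting C8 cation would be captured by one enol ether arm to give A9.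
- For: the most congested bond, ring B and the C9 carbonyl form in one step without rearrangement, the precursor is symmetric, and C7 can direct which arm reacts and so set C5.
- Against: A9 has a methylene at C2, so a late allylic oxidation is needed in a molecule with many competing allylic C–H bonds.
- Against: the hydrogen-atom donor and the oxidant can also attack the enol ethers, and a 1,2-hydride shift from C7 to the C8 cation would erase the stereocentre.
- Comparison: Alternative 3 is stronger in making C8–C1 directly. The chosen route offers the correct oxidation level at C2 and C4 from diketene and needs no late C–H oxidation.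

Key step: step 8

Assumption: the sense of induction of the copper hydride catalyst on enoate 3 cannot be predicted with confidence; step 2 is written with (S)-p-tol-BINAP, and the mirror-image ligand is used if that is the one giving (S)-4.

Assumption: the enol tautomers of the triketone are one compound; 28 is written as the C4 enol.

Step 1
Reactants: 1 2,2-dimethylcyclopentane-1,3-dione; 2 triethyl phosphonoacetate
Product: 3 ethyl (2E)-2-(2,2-dimethyl-3-oxocyclopentylidene)acetate
Conditions: NaH (1.0 equiv), THF, 0 °C to 60 °C
Reagents that add atoms: none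
Why: Horner–Wadsworth–Emmons olefination; the non-enolisable 1,3-dione is activated by its second carbonyl whereas the product ketone is an ordinary hindered ketone, so the reaction should stop after one olefination, and the ester takes the E position away from the gem-dimethyl carbon.

Step 2
Reactants: 3 ethyl (2E)-2-(2,2-dimethyl-3-oxocyclopentylidene)acetate
Product: 4 ethyl 2-[(1S)-2,2-dimethyl-3-oxocyclopentyl]acetate
Conditions: Cu(OAc)2 (divalent copper, 3 mol %), (S)-p-tol-BINAP, (EtO)2MeSiH, t-BuOH, toluene, 0 °C
Reagents that add atoms: none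
Why: Asymmetric conjugate reduction of a β,β-disubstituted enoate by a bisphosphine-bound monovalent copper hydride; hydride adds to one face of the C=C, whose β-carbon has clearly different flanks (quaternary carbon against CH2), and this sets C7; t-BuOH protonates the copper enolate, and any hydrosilylation of the hindered ketone is harmless because steps 3 and 4 pass through the alcohol.

Step 3
Reactants: 4 ethyl 2-[(1S)-2,2-dimethyl-3-oxocyclopentyl]acetate
Product: 5 (3S)-3-(2-hydroxyethyl)-2,2-dimethylcyclopentan-1-ol (both C1 epimers)
Conditions: LiAlH4, THF, 0 °C to rt; aq. NaOH work-up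
Reagents that add atoms: none
Why: Hydride reduction of ester and ketone together; C7 is not touched and the carbinol epimers converge in step 4.

Step 4
Reactants: 5 (3S)-3-(2-hydroxyethyl)-2,2-dimethylcyclopentan-1-ol
Product: 6 2-[(1S)-2,2-dimethyl-3-oxocyclopentyl]acetaldehyde
Conditions: (COCl)2, DMSO, CH2Cl2, −78 °C; Et3N, −78 to 0 °C
Reagents that add atoms: none
Why: Swern oxidation of both alcohols; C7 is β to both carbonyls and cannot epimerise, and the aldehyde is used without storage.

Step 5
Reactants: 6 2-[(1S)-2,2-dimethyl-3-oxocyclopentyl]acetaldehyde; 7 isopropyltriphenylphosphonium iodide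
Product: 8 (3S)-2,2-dimethyl-3-(3-methylbut-2-en-1-yl)cyclopentan-1-one
Conditions: 7, n-BuLi, THF, 0 °C; then 6, −78 °C to rt
Reagents that add atoms: none
Why: Wittig olefination with the non-stabilised isopropylidene ylide, which at low temperature takes the aldehyde and leaves the ketone beside the quaternary carbon; this completes the prenyl group.

Step 6
Reactants: 8 (3S)-2,2-dimethyl-3-(3-methylbut-2-en-1-yl)cyclopentan-1-one; 9 geranyl bromide
Product: 11 (3R,5RS)-5-[(2E)-3,7-dimethylocta-2,6-dien-1-yl]-2,2-dimethyl-3-(3-methylbut-2-en-1-yl)cyclopentan-1-one, via lithium enolate 10 (not isolated)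
Conditions: LiN(i-Pr)2 (1.05 equiv), THF, −78 °C; 9, −78 to 0 °C
Reagents that add atoms: none
Why: Enolate alkylation; C5 is the only enolisable carbon, the allylic bromide reacts by SN2 with retention of the E-alkene, and the C5 configuration is irrelevant because step 7 flattens it (the C3 descriptor changes only through priorities).

Step 7
Reactants: 11 (3R,5RS)-5-geranyl-2,2-dimethyl-3-prenylcyclopentan-1-one
Product: 12 {[(4R)-2-geranyl-5,5-dimethyl-4-prenylcyclopent-1-en-1-yl]oxy}trimethylsilane
Conditions: Me3SiOTf (1.3 equiv), Et3N (2 equiv), CH2Cl2, 0 °C to rt; pentane, cold aq. NaHCO3; filtration through basic alumina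
Reagents that add atoms: trimethylsilyl trifluoromethanesulfonate, C[Si](C)(C)OS(=O)(=O)C(F)(F)F
Why: Soft enolisation: the silyl triflate activates the carbonyl oxygen while triethylamine removes the single α-hydrogen, so both C5 epimers of 11 converge on the only possible (tetrasubstituted) silyl enol ether without a metal enolate; excess amine keeps triflic acid from the side-chain alkenes, and isolation removes amine and ammonium salt, which would otherwise consume diketene in step 8.

Step 8
Reactants: 12 {[(4R)-2-geranyl-5,5-dimethyl-4-prenylcyclopent-1-en-1-yl]oxy}trimethylsilane; 13 diketene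
Product: 16 cis-fused (2R,3aR,7aR)-3a-geranyl-7a-hydroxy-1,1-dimethyl-2-prenylhexahydroindane-4,6-dione, via lithium enolate 14 (not isolated), via acetoacetyl ketone enolate 15 (not isolated)
Conditions: MeLi (1.0 equiv), THF, 0 °C to rt; then 13, −78 to −20 °C; aq. NH4Cl
Reagents that add atoms: none
Why: MeLi cleaves the O–Si bond of 12 to the amine-free lithium enolate 14 and Me4Si; C5 of 14 attacks the lactone carbonyl of 13, the four-membered ring opens by acyl–oxygen cleavage to the acetoacetyl group as its terminal lithium enolate 15, and that carbon (the future C1) adds to the C9 ketone. The closest known reaction type is the acylation–aldol annulation of cyclopentanone lithium enolates with diketene. One ring is closed, the six-membered dione ring C1–C2–C3–C4–C5–C9, by a 6-(enolexo)-exo-trig aldol addition, after the C5–C4 bond has formed intermolecularly. C5 is set in the acylation by the C7 prenyl group, which covers one face of the flat enolate so that 13 should enter from the other face (C4 trans to prenyl, geranyl cis to prenyl). C9 is set by the tether, since the C1 enolate hangs from the C4 face and can reach the carbonyl only from that face, which gives the cis fusion with the hydroxyl cis to the C5 geranyl group. The step needs C- over O-acylation (lithium counter-ion, ether solvent, no amine) and aldol closure faster than proton transfer from the C3 methylene to the terminal enolate; the closure is intramolecular, and the alkoxide formed then deprotonates C3, which makes the sequence irreversible. Regiochemistry needs no control because C8 is quaternary and 14 is the only enolate the ketone can form.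

Step 9
Reactants: 16 cis-fused 3a-geranyl-7a-hydroxy-1,1-dimethyl-2-prenylhexahydroindane-4,6-dione
Product: 18 (1R,5S,7R)-5-geranyl-8,8-dimethyl-7-prenylbicyclo[3.3.1]nonane-2,4,9-trione, via C1 phenyl-λ3-iodanyl ketone 17 (not isolated)
Conditions: PhI(OAc)2 (1.2 equiv), KOH (5 equiv), MeOH, 0 °C; then 1 M HCl to pH 3
Reagents that add atoms: none
Why: Hypervalent-iodine oxidative ring expansion (semipinacol-type 1,2-shift), known for fused hydroxy β-diketones of this kind: the extended enolate is functionalised at C1 by trivalent iodine, and the C9 alkoxide then pushes C8 from C9 to C1 with loss of the aryl iodide, which makes ring B and the C9 ketone; C1 can only take the configuration the bridge allows, and the diketonate form of C2/C4 suppresses retro-aldol cleavage in KOH.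

Step 10
Reactants: 18 (1R,5S,7R)-5-geranyl-8,8-dimethyl-7-prenylbicyclo[3.3.1]nonane-2,4,9-trione
Product: 19 (1R,5S,7R)-5-geranyl-4-methoxy-8,8-dimethyl-7-prenylbicyclo[3.3.1]non-3-ene-2,9-dione
Conditions: Me3SiCHN2, MeOH–toluene (1:4), 0 °C to rt; chromatography
Reagents that add atoms: (trimethylsilyl)diazomethane, C[Si](C)(C)C=[N+]=[N-]
Why: Neutral O-methylation of the vinylogous acid by diazomethane released in the flask, which leaves the side-chain alkenes alone; the C4 oxygen, remote from the C8 gem-dimethyl group, should be methylated preferentially, giving the isomer whose C2 ketone sits next to C1–H, and material methylated on the other oxygen is hydrolysed back to 18 and recycled.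

Step 11
Reactants: 19 (1R,5S,7R)-5-geranyl-4-methoxy-8,8-dimethyl-7-prenylbicyclo[3.3.1]non-3-ene-2,9-dione; 9 geranyl bromide
Product: 21 (1R,5S,7R)-1,5-digeranyl-4-methoxy-8,8-dimethyl-7-prenylbicyclo[3.3.1]non-3-ene-2,9-dione, via bridgehead lithium enolate 20 (not isolated)
Conditions: LiN(i-Pr)2 (1.5 equiv), THF, −78 °C; 9 (3 equiv), −78 to −20 °C
Reagents that add atoms: none
Why: Bridgehead enolate alkylation, known for enol ethers of bicyclo[3.3.1]nonane-2,4,9-triones: C1–H lies between the C2 and C9 carbonyls and is the α' position of the vinylogous ester, and the pyramidal anion is alkylated at carbon with retention, the only geometry the bicycle allows; SN2 attack on the primary allylic bromide keeps the geranyl group linear and E.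

Step 12
Reactants: 22 3,4-dihydroxybenzoic acid
Product: 23 tert-butyldimethylsilyl 3,4-bis(tert-butyldimethylsilyloxy)benzoate
Conditions: t-BuMe2SiCl (3.5 equiv), imidazole, DMF, rt
Reagents that add atoms: tert-butyldimethylsilyl chloride, CC(C)(C)[Si](C)(C)Cl
Why: Exhaustive silylation of both phenols and the acid; the silyl ester is the handle for step 13.

Step 13
Reactants: 23 tert-butyldimethylsilyl 3,4-bis(tert-butyldimethylsilyloxy)benzoate
Product: 24 3,4-bis(tert-butyldimethylsilyloxy)benzoyl chloride
Conditions: (COCl)2, DMF (cat.), CH2Cl2, 0 °C to rt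
Reagents that add atoms: oxalyl chloride, O=C(Cl)C(=O)Cl
Why: Silyl esters are converted directly into acid chlorides by oxalyl chloride and catalytic DMF without release of HCl, so the aryl silyl ethers remain.

Step 14
Reactants: 21 (1R,5S,7R)-1,5-digeranyl-4-methoxy-8,8-dimethyl-7-prenylbicyclo[3.3.1]non-3-ene-2,9-dione; 24 3,4-bis(tert-butyldimethylsilyloxy)benzoyl chloride
Product: 26 (1S,5S,7R)-3-[3,4-bis(tert-butyldimethylsilyloxy)benzoyl]-1,5-digeranyl-4-methoxy-8,8-dimethyl-7-prenylbicyclo[3.3.1]non-3-ene-2,9-dione, via C3 vinyllithium 25 (not isolated)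
Conditions: lithium 2,2,6,6-tetramethylpiperidide (2 equiv), THF, −78 °C; 24 (3 equiv), −78 to −40 °C
Reagents that add atoms: none
Why: With both bridgeheads quaternary, the vinylic C3–H (α to the C2 ketone, β to the methoxy group) is the only acidic proton; the vinyllithium is acylated at carbon by the acid chloride, a known substitution for this class of enol ethers (the C1 descriptor changes only through priorities).

Step 15
Reactants: 26 (1S,5S,7R)-3-[3,4-bis(tert-butyldimethylsilyloxy)benzoyl]-1,5-digeranyl-4-methoxy-8,8-dimethyl-7-prenylbicyclo[3.3.1]non-3-ene-2,9-dione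
Product: 27 (1S,5S,7R)-3-[3,4-bis(tert-butyldimethylsilyloxy)benzoyl]-1,5-digeranyl-4-hydroxy-8,8-dimethyl-7-prenylbicyclo[3.3.1]non-3-ene-2,9-dione
Conditions: LiCl (10 equiv), DMSO, 120 °C; dilute HCl work-up
Reagents that add atoms: none
Why: Krapcho-type SN2 demethylation of the vinylogous methyl ester by chloride, with a triketonate as leaving group; the conditions are neutral and non-hydrolytic, no stereocentre is involved, and any aryl silyl ether lost here is removed in step 16 anyway.

Step 16
Reactants: 27 (1S,5S,7R)-3-[3,4-bis(tert-butyldimethylsilyloxy)benzoyl]-1,5-digeranyl-4-hydroxy-8,8-dimethyl-7-prenylbicyclo[3.3.1]non-3-ene-2,9-dione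
Product: 28 CNP0178719.1
Conditions: Bu4NF, AcOH, THF, 0 °C, under argon
Reagents that add atoms: none
Why: Fluoride cleavage of the two aryl silyl ethers, buffered with acetic acid so that neither the catechol nor the triketone sits as its anion in air, where oxidation or cyclisation onto a side-chain alkene could begin.

## Compound list

1 | 2,2-dimethylcyclopentane-1,3-dione | CC1(C)C(=O)CCC1=O | starting material
2 | triethyl phosphonoacetate | CCOC(=O)CP(=O)(OCC)OCC | starting material
3 | ethyl (2E)-2-(2,2-dimethyl-3-oxocyclopentylidene)acetate | CCOC(=O)/C=C1\CCC(=O)C1(C)C | intermediate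
4 | ethyl 2-[(1S)-2,2-dimethyl-3-oxocyclopentyl]acetate | O=C1CC[C@@H](CC(=O)OCC)C1(C)C | intermediate
5 | (3S)-3-(2-hydroxyethyl)-2,2-dimethylcyclopentan-1-ol, both C1 epimers | OC1CC[C@@H](CCO)C1(C)C | intermediate
6 | 2-[(1S)-2,2-dimethyl-3-oxocyclopentyl]acetaldehyde | O=C1CC[C@@H](CC=O)C1(C)C | intermediate
7 | isopropyltriphenylphosphonium iodide | CC(C)[P+](c1ccccc1)(c1ccccc1)c1ccccc1.[I-] | starting material
8 | (3S)-2,2-dimethyl-3-(3-methylbut-2-en-1-yl)cyclopentan-1-one | O=C1CC[C@@H](CC=C(C)C)C1(C)C | intermediate
9 | geranyl bromide, (2E)-1-bromo-3,7-dimethylocta-2,6-diene | BrC/C=C(\C)CCC=C(C)C | starting material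
10 | lithium enolate of 8 (C9=C5 enolate, C7 unchanged) | [Li]OC1=CC[C@@H](CC=C(C)C)C1(C)C | intermediate (not isolated)
11 | (3R,5RS)-5-[(2E)-3,7-dimethylocta-2,6-dien-1-yl]-2,2-dimethyl-3-(3-methylbut-2-en-1-yl)cyclopentan-1-one | O=C1C(C/C=C(\C)CCC=C(C)C)C[C@@H](CC=C(C)C)C1(C)C | intermediate
12 | {[(4R)-2-geranyl-5,5-dimethyl-4-prenylcyclopent-1-en-1-yl]oxy}trimethylsilane | C[Si](C)(C)OC1=C(C/C=C(\C)CCC=C(C)C)C[C@@H](CC=C(C)C)C1(C)C | intermediate
13 | diketene, 4-methyleneoxetan-2-one | C=C1CC(=O)O1 | starting material
14 | lithium enolate of 11 (tetrasubstituted C9=C5 enolate) | [Li]OC1=C(C/C=C(\C)CCC=C(C)C)C[C@@H](CC=C(C)C)C1(C)C | intermediate (not isolated)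
15 | 2-acetoacetyl-2-geranyl-5,5-dimethyl-4-prenylcyclopentanone as its terminal lithium enolate (acyl group trans to prenyl) | C=C(O[Li])CC(=O)[C@]1(C/C=C(\C)CCC=C(C)C)C[C@@H](CC=C(C)C)C(C)(C)C1=O | intermediate (not isolated)
16 | cis-fused (2R,3aR,7aR)-3a-geranyl-7a-hydroxy-1,1-dimethyl-2-prenylhexahydroindane-4,6-dione (hydroxyl, geranyl and prenyl on one face) | O=C1CC(=O)[C@]2(C/C=C(\C)CCC=C(C)C)C[C@@H](CC=C(C)C)C(C)(C)[C@]2(O)C1 | intermediate
17 | C1-[methoxy(phenyl)-λ3-iodanyl] derivative of 16 (C1 is the CH2 between the carbinol and the C2 ketone) | O=C1CC(=O)[C@]2(C/C=C(\C)CCC=C(C)C)C[C@@H](CC=C(C)C)C(C)(C)[C@]2(O)C1I(OC)c1ccccc1 | intermediate (not isolated)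
18 | (1R,5S,7R)-5-geranyl-8,8-dimethyl-7-prenylbicyclo[3.3.1]nonane-2,4,9-trione (enolised between C2 and C4; prenyl equatorial on ring B) | CC(C)=CCC/C(C)=C/C[C@]12C[C@@H](CC=C(C)C)C(C)(C)[C@H](C(=O)CC1=O)C2=O | intermediate
19 | (1R,5S,7R)-5-geranyl-4-methoxy-8,8-dimethyl-7-prenylbicyclo[3.3.1]non-3-ene-2,9-dione | CC(C)=CCC/C(C)=C/C[C@]12C[C@@H](CC=C(C)C)C(C)(C)[C@H](C(=O)C=C1OC)C2=O | intermediate
20 | C1-lithio derivative (bridgehead enolate) of 19 | CC(C)=CCC/C(C)=C/C[C@]12C[C@@H](CC=C(C)C)C(C)(C)[C@]([Li])(C(=O)C=C1OC)C2=O | intermediate (not isolated)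
21 | (1R,5S,7R)-1,5-digeranyl-4-methoxy-8,8-dimethyl-7-prenylbicyclo[3.3.1]non-3-ene-2,9-dione | CC(C)=CCC/C(C)=C/C[C@]12C[C@@H](CC=C(C)C)C(C)(C)[C@](C/C=C(\C)CCC=C(C)C)(C(=O)C=C1OC)C2=O | intermediate
22 | 3,4-dihydroxybenzoic acid | O=C(O)c1ccc(O)c(O)c1 | starting material
23 | tert-butyldimethylsilyl 3,4-bis(tert-butyldimethylsilyloxy)benzoate | CC(C)(C)[Si](C)(C)OC(=O)c1ccc(O[Si](C)(C)C(C)(C)C)c(O[Si](C)(C)C(C)(C)C)c1 | intermediate
24 | 3,4-bis(tert-butyldimethylsilyloxy)benzoyl chloride | O=C(Cl)c1ccc(O[Si](C)(C)C(C)(C)C)c(O[Si](C)(C)C(C)(C)C)c1 | intermediate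
25 | C3-lithio derivative of 21 | CC(C)=CCC/C(C)=C/C[C@]12C[C@@H](CC=C(C)C)C(C)(C)[C@](C/C=C(\C)CCC=C(C)C)(C(=O)C([Li])=C1OC)C2=O | intermediate (not isolated)
26 | (1S,5S,7R)-3-[3,4-bis(tert-butyldimethylsilyloxy)benzoyl]-1,5-digeranyl-4-methoxy-8,8-dimethyl-7-prenylbicyclo[3.3.1]non-3-ene-2,9-dione | CC(C)=CCC/C(C)=C/C[C@]12C[C@@H](CC=C(C)C)C(C)(C)[C@](C/C=C(\C)CCC=C(C)C)(C(=O)C(C(=O)c3ccc(O[Si](C)(C)C(C)(C)C)c(O[Si](C)(C)C(C)(C)C)c3)=C1OC)C2=O | intermediate
27 | (1S,5S,7R)-3-[3,4-bis(tert-butyldimethylsilyloxy)benzoyl]-1,5-digeranyl-4-hydroxy-8,8-dimethyl-7-prenylbicyclo[3.3.1]non-3-ene-2,9-dione | CC(C)=CCC/C(C)=C/C[C@]12C[C@@H](CC=C(C)C)C(C)(C)[C@](C/C=C(\C)CCC=C(C)C)(C(=O)C(C(=O)c3ccc(O[Si](C)(C)C(C)(C)C)c(O[Si](C)(C)C(C)(C)C)c3)=C1O)C2=O | intermediate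
28 | CNP0178719.1, (1S,5S,7R)-3-(3,4-dihydroxybenzoyl)-1,5-digeranyl-4-hydroxy-8,8-dimethyl-7-prenylbicyclo[3.3.1]non-3-ene-2,9-dione | CC(C)=CCC/C(C)=C/C[C@]12C[C@@H](CC=C(C)C)C(C)(C)[C@](C/C=C(\C)CCC=C(C)C)(C(=O)C(C(=O)c3ccc(O)c(O)c3)=C1O)C2=O | target

## Step count and least certain steps

Total step count: 16. Longest linear sequence: 14 steps (steps 1–11 and 14–16, from 1); steps 12 and 13 make 24 and join at step 14.

**Step 8 (key step).**
- What may go wrong: proton transfer from the doubly activated C3 methylene to the terminal enolate 15 may outrun aldol addition to C9, a carbonyl between two quaternary carbons, and leave open-chain material.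
- O-acylation of the enolate or enolate-initiated oligomerisation of diketene may consume the reagents.
- Facial discrimination may be incomplete, since the only bias is the C7 prenyl group two atoms from C5.
- Fallback (acylation and ring closure as two operations): from 12, the enolate is generated and acylated as before but quenched cold with acetic acid, and the open-chain 2-acetoacetyl-2-geranyl-5,5-dimethyl-4-prenylcyclopentanone F1 is isolated (a C5 epimer, if formed, is removed here). F1 is then treated with 2.2 equiv of LiN(i-Pr)2 (THF, −78 to 0 °C). This forms the 1,3-diketone dianion, whose terminal carbanion adds to C9 with no internal proton source left, and returns the route to 16.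

**Step 2.**
- What may go wrong: enantioselectivity may be insufficient, because an exocyclic ylidene acetate whose β-carbon carries two ring carbons is not a well-mapped substrate for copper hydride.
- E/Z isomerisation of 3 before hydride transfer would erode it further, and 1,2-reduction competes.
- Fallback (iminium catalysis in place of copper hydride): from 3, i-Bu2AlH (CH2Cl2, −78 °C) reduces ester and ketone to (E)-3-(2-hydroxyethylidene)-2,2-dimethylcyclopentan-1-ol F2. Dess–Martin periodinane oxidises both alcohols to (2E)-2-(2,2-dimethyl-3-oxocyclopentylidene)acetaldehyde F3. Transfer hydrogenation of F3 with diethyl 2,6-dimethyl-1,4-dihydropyridine-3,5-dicarboxylate and a 2-tert-butyl-3-methylimidazolidin-4-one salt (20 mol %, CHCl3, −30 °C) reduces the enal C=C enantioselectively, tolerates the ketone and converges E and Z isomers. The product is 6, where the route is rejoined with the same step count.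

**Step 9.**
- What may go wrong: trivalent iodine may be transferred to the doubly activated C3 and give a stable iodonium ylide that does not rearrange.
- Methanol may be captured at C1 in place of the carbon shift, or the electron-rich side-chain alkenes may be oxidised.
- Fallback (leaving group placed on C1 through a silyl dienol ether): from 16, Me3SiOTf and Et3N (CH2Cl2, 0 °C) give the tris(trimethylsilyl) derivative F4, a 1,3-bis(silyloxy)diene with the tertiary alcohol silylated as well. Such dienes react with electrophiles at the terminal carbon, so N-bromosuccinimide (1 equiv, THF, −78 °C) should give the C1 bromide F5. Bu4NF (THF, 0 °C) then frees the C9 alkoxide, which expels bromide through the same 1,2-shift of C8 and gives 18.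

**Step 10.**
- What may go wrong: methylation may occur on the C2 oxygen rather than the C4 oxygen. The two enol oxygens differ only in their distance from the gem-dimethyl and geranyl groups, and the wrong isomer lacks the C2 ketone that acidifies C1–H.
- Fallback (second geranyl group introduced before the bicycle exists, so the regiochemistry no longer matters): from 16, 3.2 equiv of LiN(i-Pr)2 (THF, −78 to 0 °C) give the alkoxide–diketonate–C1 carbanion, and 9 alkylates it at the only γ-carbon to give the C1-geranyl hydroxy dione F6. The conditions of step 9 convert F6 into the 1,5-digeranyl trione F7. Methylation as in step 10 gives 21 together with its 2-methoxy regioisomer F8, both of which have only the C3 proton left. 21 re-enters at step 14. F8 is aroylated under the conditions of step 14 to F9 and demethylated under those of step 15 to 27, where the two series converge.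

**Step 11.**
- What may go wrong: kinetic removal of the exposed vinylic C3–H may compete with removal of C1–H.
- Alkylation of the hindered, pyramidal C1 anion beside the quaternary C8 may be slow, so that the anion decays or the amide adds to the enone; SN2' attack would give the branched isomer.
- Fallback (C3 blocked as a vinylsilane): from 19, lithium 2,2,6,6-tetramethylpiperidide in the presence of Me3SiCl (THF, −78 °C) traps the kinetic C3 anion as the 3-trimethylsilyl derivative F10. LiN(i-Pr)2 and then 9 alkylate the bridgehead to give F11. Bu4NF (THF, 0 °C) removes the vinylsilane and gives 21.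

## Further compounds

F1 | step 8 | 2-acetoacetyl-2-geranyl-5,5-dimethyl-4-prenylcyclopentan-1-one (acyl group trans to prenyl) | CC(=O)CC(=O)[C@]1(C/C=C(\C)CCC=C(C)C)C[C@@H](CC=C(C)C)C(C)(C)C1=O
F2 | step 2 | (E)-3-(2-hydroxyethylidene)-2,2-dimethylcyclopentan-1-ol | OC/C=C1\CCC(O)C1(C)C
F3 | step 2 | (2E)-2-(2,2-dimethyl-3-oxocyclopentylidene)acetaldehyde | O=C/C=C1\CCC(=O)C1(C)C
F4 | step 9 | tris(trimethylsilyl) derivative of 16: 4,6-bis(trimethylsilyloxy)diene with 7a-trimethylsilyloxy group | C[Si](C)(C)OC=1C=C(O[Si](C)(C)C)[C@]2(C/C=C(\C)CCC=C(C)C)C[C@@H](CC=C(C)C)C(C)(C)[C@]2(O[Si](C)(C)C)C=1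
F5 | step 9 | C1-bromo enone from F4: 7-bromo-3a-geranyl-1,1-dimethyl-2-prenyl-4,7a-bis(trimethylsilyloxy)tetrahydroindan-6-one | O=C1C=C(O[Si](C)(C)C)[C@]2(C/C=C(\C)CCC=C(C)C)C[C@@H](CC=C(C)C)C(C)(C)[C@]2(O[Si](C)(C)C)C1Br
F6 | step 10 | C1-geranyl derivative of 16 (3a,7-digeranyl-7a-hydroxy-1,1-dimethyl-2-prenylhexahydroindane-4,6-dione) | O=C1CC(=O)[C@]2(C/C=C(\C)CCC=C(C)C)C[C@@H](CC=C(C)C)C(C)(C)[C@]2(O)C1C/C=C(\C)CCC=C(C)C
F7 | step 10 | 1,5-digeranyl-8,8-dimethyl-7-prenylbicyclo[3.3.1]nonane-2,4,9-trione | CC(C)=CCC/C(C)=C/C[C@]12C[C@@H](CC=C(C)C)C(C)(C)[C@](C/C=C(\C)CCC=C(C)C)(C(=O)CC1=O)C2=O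
F8 | step 10 | 1,5-digeranyl-2-methoxy-8,8-dimethyl-7-prenylbicyclo[3.3.1]non-2-ene-4,9-dione | CC(C)=CCC/C(C)=C/C[C@]12C[C@@H](CC=C(C)C)C(C)(C)[C@](C/C=C(\C)CCC=C(C)C)(C(OC)=CC1=O)C2=O
F9 | step 10 | 3-[3,4-bis(tert-butyldimethylsilyloxy)benzoyl]-1,5-digeranyl-2-methoxy-8,8-dimethyl-7-prenylbicyclo[3.3.1]non-2-ene-4,9-dione | CC(C)=CCC/C(C)=C/C[C@]12C[C@@H](CC=C(C)C)C(C)(C)[C@](C/C=C(\C)CCC=C(C)C)(C(OC)=C(C(=O)c3ccc(O[Si](C)(C)C(C)(C)C)c(O[Si](C)(C)C(C)(C)C)c3)C1=O)C2=O
F10 | step 11 | 5-geranyl-4-methoxy-8,8-dimethyl-7-prenyl-3-(trimethylsilyl)bicyclo[3.3.1]non-3-ene-2,9-dione | CC(C)=CCC/C(C)=C/C[C@]12C[C@@H](CC=C(C)C)C(C)(C)[C@H](C(=O)C([Si](C)(C)C)=C1OC)C2=O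
F11 | step 11 | 1,5-digeranyl-4-methoxy-8,8-dimethyl-7-prenyl-3-(trimethylsilyl)bicyclo[3.3.1]non-3-ene-2,9-dione | CC(C)=CCC/C(C)=C/C[C@]12C[C@@H](CC=C(C)C)C(C)(C)[C@](C/C=C(\C)CCC=C(C)C)(C(=O)C([Si](C)(C)C)=C1OC)C2=O
A1 | alternative 1 | mesityl oxide | CC(=O)C=C(C)C
A2 | alternative 1 | 4-methyl-2-(triisopropylsilyloxy)penta-1,3-diene | C=C(O[Si](C(C)C)(C(C)C)C(C)C)C=C(C)C
A3 | alternative 1 | 3-acryloyloxazolidin-2-one | C=CC(=O)N1CCOC1=O
A4 | alternative 1 | 3-[2,2-dimethyl-4-(triisopropylsilyloxy)cyclohex-3-ene-1-carbonyl]oxazolidin-2-one | O=C([C@@H]1CCC(O[Si](C(C)C)(C(C)C)C(C)C)=CC1(C)C)N1CCOC1=O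
A5 | alternative 2 | bis(1,3-dioxoisoindolin-2-yl) 4-methoxy-8,8-dimethyl-2,9-dioxo-7-prenylbicyclo[3.3.1]non-3-ene-1,5-dicarboxylate | O=C(ON3C(=O)c4ccccc4C3=O)[C@]12C[C@@H](CC=C(C)C)C(C)(C)[C@](C(=O)ON3C(=O)c4ccccc4C3=O)(C(=O)C=C1OC)C2=O
A6 | alternative 2 | geranyl methyl carbonate | COC(=O)OC/C=C(\C)CCC=C(C)C
A7 | alternative 2 | 1,5-digeranyl-4-methoxy-8,8-dimethyl-7-prenylbicyclo[3.3.1]non-3-ene-2,9-dione | [C@]12(C/C=C(\C)CCC=C(C)C)C[C@@H](CC=C(C)C)C(C)(C)[C@](C/C=C(\C)CCC=C(C)C)(C(=O)C=C1OC)C2=O
A8 | alternative 3 | 6-geranyl-6-(2-isopropenyl-5-methylhex-4-en-1-yl)-1,5-dimethoxycyclohexa-1,4-diene | COC1=CCC=C(OC)C1(C/C=C(\C)CCC=C(C)C)C[C@@H](CC=C(C)C)C(C)=C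
A9 | alternative 3 | 5-geranyl-4-methoxy-8,8-dimethyl-7-prenylbicyclo[3.3.1]non-3-en-9-one | [C@]12(C/C=C(\C)CCC=C(C)C)C[C@@H](CC=C(C)C)C(C)(C)[C@H](CC=C1OC)C2=O
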